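**Plan**

- Retrosynthesis: after removal of the two phenol protecting groups and reversal of an allyl-to-prenyl cross-metathesis, ring C is cut in one operation at O1–C2, C2–C3 and C4–OH. This leaves a ring A 2-vinylphenol, 4-acetoxybenzaldehyde (ring B plus C2) and water.
- Enabling feature: C4 is a benzylic carbinol carbon on ring A, where O1, the 5-oxygen and the 7-methoxy group all stabilise a C4 cation. C2 is the O1-bearing benzylic carbon next to ring B, and only the C3 methylene lies between the two.
- Forward: ring A is dressed from 2,4,6-trihydroxybenzaldehyde (4-O-methylation, O-allylation, silylation, Claisen shift of allyl to the future C8, methylenation). Ring C then closes between the finished rings A and B in a single asymmetric Prins step.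
- The C8 side chain is carried through the acid step as allyl, because a prenyl group ortho to the free phenol would cyclise to a chroman under strong acid. It is converted to prenyl afterwards, and the acetate and silyl ether are then removed.
- Stereochemistry: C2 (S) comes from the chiral confined acid in the C2–C3 bond formation. C4 (R) comes from pseudo-axial water capture trans to the C2 aryl group, reinforced by peri strain with the 5-silyloxy group.

Key step: step 6

Assumption: whichever enantiomer of the imidodiphosphorimidate catalyst gives 2S is used; the sense of induction is checked in a test reaction.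

**Route**

Step 1
Reactants: 1 2,4,6-trihydroxybenzaldehyde
Product: 2 2,6-dihydroxy-4-methoxybenzaldehyde
Conditions: MeI (1.05 equiv), CsHCO3, MeCN, 40 °C
Reagents that add atoms: iodomethane, CI
Why: Williamson O-methylation in which the weak base ionises only the 4-hydroxyl, the most acidic one and the only one not hydrogen-bonded to the formyl group.

Step 2
Reactants: 2 2,6-dihydroxy-4-methoxybenzaldehyde; 3 allyl bromide
Product: 4 2-(allyloxy)-6-hydroxy-4-methoxybenzaldehyde
Conditions: K2CO3, acetone, reflux
Reagents that add atoms: none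
Why: Williamson O-allylation of one of two equivalent hydroxyls, after which the remaining hydroxyl stays chelated to the carbonyl and should resist a second alkylation.

Step 3
Reactants: 4 2-(allyloxy)-6-hydroxy-4-methoxybenzaldehyde
Product: 5 2-(allyloxy)-4-methoxy-6-(triisopropylsilyloxy)benzaldehyde
Conditions: TIPSCl, imidazole, DMAP (cat.), DMF, rt to 40 °C
Reagents that add atoms: triisopropylsilyl chloride, CC(C)[Si](Cl)(C(C)C)C(C)C
Why: Silyl ether formation on the only free phenol fixes, before the allyl shift, which ortho oxygen remains masked, so the two ortho oxygens never have to be told apart by selectivity.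

Step 4
Reactants: 5 2-(allyloxy)-4-methoxy-6-(triisopropylsilyloxy)benzaldehyde
Product: 7 3-allyl-2-hydroxy-4-methoxy-6-(triisopropylsilyloxy)benzaldehyde, via 6-allylcyclohexa-2,4-dienone 6 (not isolated)
Conditions: N,N-diethylaniline, 190 °C, sealed tube
Reagents that add atoms: none
Why: Aromatic Claisen rearrangement ([3,3]-sigmatropic shift) delivers the allyl group to the only unsubstituted ortho carbon and the dienone tautomerises to the phenol, which is the hydroxyl that will become O1.

Step 5
Reactants: 7 3-allyl-2-hydroxy-4-methoxy-6-(triisopropylsilyloxy)benzaldehyde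
Product: 8 2-allyl-3-methoxy-5-(triisopropylsilyloxy)-6-vinylphenol
Conditions: Ph3PCH3Br (3 equiv), KOtBu (2.9 equiv), THF, 0 °C to rt
Reagents that add atoms: methyltriphenylphosphonium bromide, C[P+](c1ccccc1)(c1ccccc1)c1ccccc1.[Br-]
Why: Wittig methylenation, in which salicylaldehydes react as their phenoxides with an excess of the non-stabilised ylide and the aryl silyl ether tolerates the cold basic medium.

Step 6
Reactants: 8 2-allyl-3-methoxy-5-(triisopropylsilyloxy)-6-vinylphenol; 9 4-acetoxybenzaldehyde
Product: 11 4-[(2S,4R)-8-allyl-4-hydroxy-7-methoxy-5-(triisopropylsilyloxy)chroman-2-yl]phenyl acetate, via aryl hemiacetal 10 (not isolated)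
Conditions: 9 (1.5 equiv), IDPi (imidodiphosphorimidate from two 3,3'-diaryl-BINOL units, N-triflyl groups on phosphorus; 5 mol%, enantiomer as required for 2S), H2O (2 equiv), CH2Cl2 (0.05 M), 0 °C
Reagents that add atoms: water, O
Why: Proposed new method: the phenol of 8 adds to the acid-activated aldehyde to give hemiacetal 10, which loses water inside the chiral ion pair to form an O-aryl oxocarbenium ion; the terminal vinyl carbon attacks its carbon (C2–C3 bond) in a 6-endo-trig Prins closure of ring C, and the resulting C4 benzylic cation, stabilised by O1, the 5-silyloxy and the 7-methoxy group, is captured by water. The closest known reaction types are imidodiphosphorimidate-catalysed asymmetric Prins cyclisations of homoallylic alcohols with aldehydes and acid-mediated condensations of 2-vinylphenols with aldehydes. C2 is set in the C–C bond-forming step by the confined chiral anion, which shields one face of the oxocarbenium ion. C4 is set by the substrate, since water adds pseudo-axially, anti to the pseudo-equatorial C2 aryl group, and the trans alcohol is also the more stable one because a pseudo-axial hydroxyl avoids peri strain with the 5-silyloxy group, so reversible ionisation at C4 should converge on (2S,4R). Chemoselectivity rests on three substrate features: the only free phenol is the one next to the vinyl group, the monosubstituted allyl group is inert to the acid where a prenyl group would not be, and the electron-poor 4-acetoxyphenyl group keeps the O1–C2 bond from ionising so that C2 is not scrambled.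

Step 7
Reactants: 11 4-[(2S,4R)-8-allyl-4-hydroxy-7-methoxy-5-(triisopropylsilyloxy)chroman-2-yl]phenyl acetate
Product: 12 4-[(2S,4R)-4-hydroxy-7-methoxy-8-(3-methylbut-2-enyl)-5-(triisopropylsilyloxy)chroman-2-yl]phenyl acetate
Conditions: second-generation Grubbs catalyst, (1,3-dimesitylimidazolidin-2-ylidene)(PCy3)Cl2Ru=CHPh (5 mol%), 2-methyl-2-butene/CH2Cl2, 40 °C, sealed
Reagents that add atoms: 2-methyl-2-butene, CC=C(C)C
Why: Olefin cross-metathesis of a terminal allyl arene with excess 2-methyl-2-butene is a standard route to a prenyl group, and the carbinol, acetate, silyl ether and both stereocentres are untouched by the ruthenium carbene.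

Step 8
Reactants: 12 4-[(2S,4R)-4-hydroxy-7-methoxy-8-(3-methylbut-2-enyl)-5-(triisopropylsilyloxy)chroman-2-yl]phenyl acetate
Product: 13 (2S,4R)-2-(4-hydroxyphenyl)-7-methoxy-8-(3-methylbut-2-enyl)-5-(triisopropylsilyloxy)chroman-4-ol
Conditions: K2CO3 (0.2 equiv), MeOH, 0 °C
Reagents that add atoms: none
Why: Base-catalysed transesterification of the aryl acetate with methanol should proceed without loss of the hindered aryl silyl ether, and neither stereocentre carries an acidic hydrogen.

Step 9
Reactants: 13 (2S,4R)-2-(4-hydroxyphenyl)-7-methoxy-8-(3-methylbut-2-enyl)-5-(triisopropylsilyloxy)chroman-4-ol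
Product: 14 (2S,4R)-2-(4-hydroxyphenyl)-7-methoxy-8-(3-methylbut-2-enyl)chroman-4,5-diol
Conditions: TBAF, AcOH (1:1), THF, 0 °C to rt
Reagents that add atoms: none
Why: Fluoride-mediated cleavage of the aryl silyl ether is driven by Si–F bond formation, and the acetic acid buffer keeps the freed 5-phenol protonated so that the neighbouring C4 carbinol does not eliminate to an ortho-quinone methide.

**Compound list**

1 | 2,4,6-trihydroxybenzaldehyde | O=Cc1c(O)cc(O)cc1O | starting material
2 | 2,6-dihydroxy-4-methoxybenzaldehyde | COc1cc(O)c(C=O)c(O)c1 | intermediate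
3 | allyl bromide | C=CCBr | starting material
4 | 2-(allyloxy)-6-hydroxy-4-methoxybenzaldehyde | COc1cc(O)c(C=O)c(OCC=C)c1 | intermediate
5 | 2-(allyloxy)-4-methoxy-6-(triisopropylsilyloxy)benzaldehyde | COc1cc(OCC=C)c(C=O)c(O[Si](C(C)C)(C(C)C)C(C)C)c1 | intermediate
6 | 6-allyl-2-formyl-5-methoxy-3-(triisopropylsilyloxy)cyclohexa-2,4-dienone (racemic) | COC1=CC(O[Si](C(C)C)(C(C)C)C(C)C)=C(C=O)C(=O)C1CC=C | intermediate (not isolated)
7 | 3-allyl-2-hydroxy-4-methoxy-6-(triisopropylsilyloxy)benzaldehyde | COc1cc(O[Si](C(C)C)(C(C)C)C(C)C)c(C=O)c(O)c1CC=C | intermediate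
8 | 2-allyl-3-methoxy-5-(triisopropylsilyloxy)-6-vinylphenol | COc1cc(O[Si](C(C)C)(C(C)C)C(C)C)c(C=C)c(O)c1CC=C | intermediate
9 | 4-acetoxybenzaldehyde | CC(=O)Oc1ccc(C=O)cc1 | starting material
10 | 4-{[2-allyl-3-methoxy-5-(triisopropylsilyloxy)-6-vinylphenoxy](hydroxy)methyl}phenyl acetate (hemiacetal, configuration undefined) | COc1cc(O[Si](C(C)C)(C(C)C)C(C)C)c(C=C)c(OC(O)c2ccc(OC(C)=O)cc2)c1CC=C | intermediate (not isolated)
11 | 4-[(2S,4R)-8-allyl-4-hydroxy-7-methoxy-5-(triisopropylsilyloxy)chroman-2-yl]phenyl acetate | COc1cc(O[Si](C(C)C)(C(C)C)C(C)C)c2c(c1CC=C)O[C@H](c1ccc(OC(C)=O)cc1)C[C@H]2O | intermediate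
12 | 4-[(2S,4R)-4-hydroxy-7-methoxy-8-(3-methylbut-2-enyl)-5-(triisopropylsilyloxy)chroman-2-yl]phenyl acetate | COc1cc(O[Si](C(C)C)(C(C)C)C(C)C)c2c(c1CC=C(C)C)O[C@H](c1ccc(OC(C)=O)cc1)C[C@H]2O | intermediate
13 | (2S,4R)-2-(4-hydroxyphenyl)-7-methoxy-8-(3-methylbut-2-enyl)-5-(triisopropylsilyloxy)chroman-4-ol | COc1cc(O[Si](C(C)C)(C(C)C)C(C)C)c2c(c1CC=C(C)C)O[C@H](c1ccc(O)cc1)C[C@H]2O | intermediate
14 | (2S,4R)-2-(4-hydroxyphenyl)-7-methoxy-8-(3-methylbut-2-enyl)chroman-4,5-diol (4,5,4'-trihydroxy-7-methoxy-8-prenylflavan) | COc1cc(O)c2c(c1CC=C(C)C)O[C@H](c1ccc(O)cc1)C[C@H]2O | target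

**Summary**

Total step count: 9. Longest linear sequence: 9 steps (1 to 14); compounds 3 and 9 are purchased.

**Steps most likely to fail**

Step 6. The electron-rich styrene may oligomerise under the strong acid. The C4 cation may lose a proton or be captured by another arene instead of water. Facial selectivity at C2 may be poor. The fallback uses known chemistry, sets out from aldehyde 7 and returns to the route at target 14. Methylmagnesium bromide (excess, THF, 0 °C) should add to 7 to give racemic 1-[3-allyl-2-hydroxy-4-methoxy-6-(triisopropylsilyloxy)phenyl]ethanol F1. MnO2 in CH2Cl2 should oxidise this to 1-[3-allyl-2-hydroxy-4-methoxy-6-(triisopropylsilyloxy)phenyl]ethanone F2. Pyrrolidine-mediated aldol condensation and oxa-Michael closure with purchased 4-(triisopropylsilyloxy)benzaldehyde (MeOH, 60 °C) should give racemic 8-allyl-7-methoxy-5-(triisopropylsilyloxy)-2-[4-(triisopropylsilyloxy)phenyl]chroman-4-one F3. Asymmetric transfer hydrogenation under kinetic resolution (RuCl(p-cymene)[(S,S)-TsDPEN], HCO2H/Et3N) should reduce only the 2S ketone, to the cis alcohol (2S,4S)-8-allyl-7-methoxy-5-(triisopropylsilyloxy)-2-[4-(triisopropylsilyloxy)phenyl]chroman-4-ol F4, and the unreacted 2R ketone is separated. Mitsunobu inversion with 4-nitrobenzoic acid (PPh3, DIAD, THF) should give the (2S,4R) 4-nitrobenzoate F5. Methanolysis (K2CO3, MeOH) should give the trans alcohol (2S,4R)-8-allyl-7-methoxy-5-(triisopropylsilyloxy)-2-[4-(triisopropylsilyloxy)phenyl]chroman-4-ol F6. Cross-metathesis as in step 7 should give the 8-prenyl bis-silyl ether F7, and buffered TBAF as in step 9 should remove both silyl groups to reach 14.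

Step 5. The ortho-phenoxide formed under the basic conditions may deactivate the formyl group so that the ylide fails to add, or the base may erode the silyl ether. The fallback is a Peterson olefination that sets out from 7 and returns at 8. (Trimethylsilyl)methylmagnesium chloride (excess, THF, 0 °C) is nucleophilic enough to add to the phenoxide aldehyde and should give the β-hydroxysilane 2-allyl-6-[1-hydroxy-2-(trimethylsilyl)ethyl]-3-methoxy-5-(triisopropylsilyloxy)phenol F8. KH (THF, 0 °C) should then effect syn-elimination of silanolate to give 8.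

Step 1. Methylation may run on to the chelated hydroxyls or to ring carbon, giving a mixture that is hard to separate. The fallback reverses the logic, setting out from 1 and returning at 2. Exhaustive O-methylation (Me2SO4, K2CO3, acetone, reflux) should give 2,4,6-trimethoxybenzaldehyde F9. AlCl3 (CH2Cl2, 0 °C to rt) should then remove only the two methyl groups ortho to the carbonyl through the aluminium chelate, giving 2.

**Further compounds**

F1 | step 6 | 1-[3-allyl-2-hydroxy-4-methoxy-6-(triisopropylsilyloxy)phenyl]ethanol (racemic) | COc1cc(O[Si](C(C)C)(C(C)C)C(C)C)c(C(C)O)c(O)c1CC=C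
F2 | step 6 | 1-[3-allyl-2-hydroxy-4-methoxy-6-(triisopropylsilyloxy)phenyl]ethanone | COc1cc(O[Si](C(C)C)(C(C)C)C(C)C)c(C(C)=O)c(O)c1CC=C
F3 | step 6 | 8-allyl-7-methoxy-5-(triisopropylsilyloxy)-2-[4-(triisopropylsilyloxy)phenyl]chroman-4-one (racemic) | COc1cc(O[Si](C(C)C)(C(C)C)C(C)C)c2c(c1CC=C)OC(c1ccc(O[Si](C(C)C)(C(C)C)C(C)C)cc1)CC2=O
F4 | step 6 | (2S,4S)-8-allyl-7-methoxy-5-(triisopropylsilyloxy)-2-[4-(triisopropylsilyloxy)phenyl]chroman-4-ol | COc1cc(O[Si](C(C)C)(C(C)C)C(C)C)c2c(c1CC=C)O[C@H](c1ccc(O[Si](C(C)C)(C(C)C)C(C)C)cc1)C[C@@H]2O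
F5 | step 6 | (2S,4R)-8-allyl-7-methoxy-5-(triisopropylsilyloxy)-2-[4-(triisopropylsilyloxy)phenyl]chroman-4-yl 4-nitrobenzoate | COc1cc(O[Si](C(C)C)(C(C)C)C(C)C)c2c(c1CC=C)O[C@H](c1ccc(O[Si](C(C)C)(C(C)C)C(C)C)cc1)C[C@H]2OC(=O)c1ccc([N+](=O)[O-])cc1
F6 | step 6 | (2S,4R)-8-allyl-7-methoxy-5-(triisopropylsilyloxy)-2-[4-(triisopropylsilyloxy)phenyl]chroman-4-ol | COc1cc(O[Si](C(C)C)(C(C)C)C(C)C)c2c(c1CC=C)O[C@H](c1ccc(O[Si](C(C)C)(C(C)C)C(C)C)cc1)C[C@H]2O
F7 | step 6 | (2S,4R)-7-methoxy-8-(3-methylbut-2-enyl)-5-(triisopropylsilyloxy)-2-[4-(triisopropylsilyloxy)phenyl]chroman-4-ol | COc1cc(O[Si](C(C)C)(C(C)C)C(C)C)c2c(c1CC=C(C)C)O[C@H](c1ccc(O[Si](C(C)C)(C(C)C)C(C)C)cc1)C[C@H]2O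
F8 | step 5 | 2-allyl-6-[1-hydroxy-2-(trimethylsilyl)ethyl]-3-methoxy-5-(triisopropylsilyloxy)phenol (racemic) | COc1cc(O[Si](C(C)C)(C(C)C)C(C)C)c(C(O)C[Si](C)(C)C)c(O)c1CC=C
F9 | step 1 | 2,4,6-trimethoxybenzaldehyde | COc1cc(OC)c(C=O)c(OC)c1
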